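**Strategy.** Everything rests on cutting the bond between the bridging methylene carbon and C3 of the α-pyrone ring. The methylene carbon sits on an arene carbon flanked by two phenolic hydroxyls, so it can be unmasked as the exocyclic terminus of an ortho-quinone methide, while pyrone C3, between the C2 lactone carbonyl and the C4 enol, is the nucleophilic carbon of a cyclic 1,3-dicarbonyl. In one operation a phenolic Mannich base expels dimethylamine, the resulting ortho-quinone methide is captured at C3 by 6-ethyl-4-hydroxy-5-methyl-2-pyrone, and both rings re-aromatise to give arzanol without protecting groups. The precursor is the dimethylaminomethyl derivative of 3-prenylphloracetophenone.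

Key step: step 5

Remark: arzanol has no stereocentre. Silyl enol ether 2 is expected as an E-rich E/Z mixture and is drawn as the E isomer; its geometry is erased in step 2.

**Step 1**
Reactants: 1 pentan-3-one
Product: 2 (E)-3-(trimethylsilyloxy)pent-2-ene
Conditions: LiN(iPr)2 (LDA, commercial solution, 1.05 equiv), THF, −78 °C; then Me3SiCl, −78 °C to rt; distillation
Reagents that add atoms: chlorotrimethylsilane, C[Si](C)(C)Cl
Why: Kinetic deprotonation of the symmetrical ketone and O-silylation of the lithium enolate (silyl enol ether formation) should give 2, whose double-bond geometry is irrelevant because it is consumed in step 2.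

**Step 2**
Reactants: 2 (E)-3-(trimethylsilyloxy)pent-2-ene; 3 malonyl dichloride
Product: 5 6-ethyl-4-hydroxy-5-methyl-2H-pyran-2-one, via triketo acid chloride 4 (not isolated)
Conditions: Et2O, −78 °C to rt
Reagents that add atoms: none
Why: C-acylation of the silyl enol ether by one acid chloride group with loss of Me3SiCl gives 4, whose enolised ethyl ketone oxygen closes onto the second acid chloride (6-membered O-acylation) to give the 4-hydroxy-2-pyrone, a known pyrone synthesis from silyl enol ethers and malonyl dichloride.

**Step 3**
Reactants: 6 1-(2,4,6-trihydroxyphenyl)ethanone (phloracetophenone); 7 1-bromo-3-methylbut-2-ene (prenyl bromide)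
Product: 8 1-[2,4,6-trihydroxy-3-(3-methylbut-2-en-1-yl)phenyl]ethanone
Conditions: 10% aq. KOH, 0 °C to rt; 6 in excess (1.5 equiv); chromatography
Reagents that add atoms: none
Why: C-allylation of the ambident phloroglucinolate in water, where hydrogen bonding to the phenolate oxygens favours attack through carbon, should give a single mono-C-prenyl regioisomer because the two free ring positions of 6 are equivalent, with the excess of 6 limiting bis-prenylation.

**Step 4**
Reactants: 8 1-[2,4,6-trihydroxy-3-(3-methylbut-2-en-1-yl)phenyl]ethanone
Product: 9 1-[3-[(dimethylamino)methyl]-2,4,6-trihydroxy-5-(3-methylbut-2-en-1-yl)phenyl]ethanone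
Conditions: CH2(NMe2)2 (2 equiv), EtOH, 0 °C to rt; product collected as the precipitated inner salt
Reagents that add atoms: bis(dimethylamino)methane, CN(C)CN(C)C
Why: Mannich aminomethylation at the only unsubstituted ring carbon, by the iminium ion released when the acidic phenol protonates the aminal, should give 9, and the excess of aminal and liberated dimethylamine holds back premature elimination.

**Step 5**
Reactants: 9 1-[3-[(dimethylamino)methyl]-2,4,6-trihydroxy-5-(3-methylbut-2-en-1-yl)phenyl]ethanone; 5 6-ethyl-4-hydroxy-5-methyl-2H-pyran-2-one
Product: 11 arzanol, via ortho-quinone methide 10 (not isolated)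
Conditions: 5 (2 equiv), MeCN, 70 °C, slow argon sweep to remove Me2NH
Reagents that add atoms: none
Why: Proton transfer from the acidic pyrone 5 to the amine of 9 gives a pyronate/ammonium pair, and 1,4-elimination of dimethylamine through the ortho-phenol gives ortho-quinone methide 10, whose exocyclic methylene is attacked by the pyronate at C3 (Michael addition), after which tautomerisation restores both the phloroglucinol and the 4-hydroxy-2-pyrone rings. The closest known reaction type is the deaminative alkylation of cyclic 1,3-dicarbonyl compounds by phenolic Mannich bases via ortho-quinone methides. No ring is closed and no stereocentre is formed. The step needs C3- over O-alkylation of the ambident pyronate, which is secured because C5 is blocked by methyl, the soft methide carbon prefers the soft carbon terminus, and any O-benzyl adduct can revert to 10 under the reaction conditions. It also needs cross-coupling over self-reaction of 10, which is secured by the excess of 5 and by the fully substituted ring of 9, which leaves no nucleophilic arene carbon. Removal of volatile dimethylamine and rearomatisation should make the addition effectively irreversible at moderate temperature, which limits scrambling of the methylene bridge.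

**Compound list**
1 | pentan-3-one | CCC(=O)CC | starting material
2 | (E)-3-(trimethylsilyloxy)pent-2-ene | C/C=C(\CC)O[Si](C)(C)C | intermediate
3 | malonyl dichloride | O=C(Cl)CC(=O)Cl | starting material
4 | 4-methyl-3,5-dioxoheptanoyl chloride | CCC(=O)C(C)C(=O)CC(=O)Cl | intermediate
5 | 6-ethyl-4-hydroxy-5-methyl-2H-pyran-2-one | CCc1oc(=O)cc(O)c1C | intermediate
6 | 1-(2,4,6-trihydroxyphenyl)ethanone (phloracetophenone) | CC(=O)c1c(O)cc(O)cc1O | starting material
7 | 1-bromo-3-methylbut-2-ene (prenyl bromide) | CC(C)=CCBr | starting material
8 | 1-[2,4,6-trihydroxy-3-(3-methylbut-2-en-1-yl)phenyl]ethanone | CC(=O)c1c(O)cc(O)c(CC=C(C)C)c1O | intermediate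
9 | 1-[3-[(dimethylamino)methyl]-2,4,6-trihydroxy-5-(3-methylbut-2-en-1-yl)phenyl]ethanone | CC(=O)c1c(O)c(CN(C)C)c(O)c(CC=C(C)C)c1O | intermediate
10 | 4-acetyl-3,5-dihydroxy-6-methylidene-2-(3-methylbut-2-en-1-yl)cyclohexa-2,4-dien-1-one (ortho-quinone methide) | C=C1C(=O)C(CC=C(C)C)=C(O)C(C(C)=O)=C1O | intermediate
11 | arzanol, 3-{[3-acetyl-2,4,6-trihydroxy-5-(3-methylbut-2-en-1-yl)phenyl]methyl}-6-ethyl-4-hydroxy-5-methyl-2H-pyran-2-one | CCc1oc(=O)c(Cc2c(O)c(CC=C(C)C)c(O)c(C(C)=O)c2O)c(O)c1C | target

**Step count and risks**
Total step count: 5. Longest linear sequence: 3 steps (1 → 2 → 5 → 11, or 6 → 8 → 9 → 11).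

Steps most likely to fail:

1. Step 5. The ortho-quinone methide may dimerise with itself, the pyronate may be alkylated on oxygen, or the methylene bridge may scramble by retro-Michael fragmentation and recombination on prolonged heating. The fallback sets out from 8 (and uses 5) and comes back at 11. Vilsmeier–Haack formylation of 8 at its free ring carbon with (chloromethylene)dimethyliminium chloride in DMF at 0 °C, followed by aqueous hydrolysis, should give 3-acetyl-2,4,6-trihydroxy-5-(3-methylbut-2-en-1-yl)benzaldehyde F1. Treating F1 with 5 and Hantzsch ester (diethyl 2,6-dimethyl-1,4-dihydropyridine-3,5-dicarboxylate) under catalytic L-proline in CH2Cl2 at room temperature should bring about Knoevenagel condensation to (E)-3-{[3-acetyl-2,4,6-trihydroxy-5-(3-methylbut-2-en-1-yl)phenyl]methylidene}-6-ethyl-5-methyl-2H-pyran-2,4(3H)-dione F2 (not isolated; geometry not controlled, drawn E). F2 should then be reduced in the flask by conjugate hydride transfer to 11. The same methylene–C3 bond is formed, first as a C=C bond, at room temperature and without a free quinone methide having to survive heating.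

2. Step 4. Dimethylamine may be lost prematurely during aminomethylation, so that the quinone methide is captured by unreacted 8 to form a symmetrical diarylmethane, and the zwitterionic Mannich base may decompose on isolation. The fallback sets out from 8 and comes back at 10. Benzotriazolylmethylation of 8 with 1H-benzotriazole-1-methanol and catalytic AcOH in dioxane at 60 °C should give 1-[3-(1H-benzotriazol-1-ylmethyl)-2,4,6-trihydroxy-5-(3-methylbut-2-en-1-yl)phenyl]ethanone F3, a neutral, chromatographable quinone methide precursor. Warming F3 with 5 and Et3N in MeCN should expel benzotriazole to give 10, which is trapped by 5 as in step 5.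

3. Step 3. The polyphenolate may be over-alkylated, O-alkylated or geminally bis-prenylated with dearomatisation. The fallback sets out from 6 and comes back at 8. Friedel–Crafts prenylation of 6 with 2-methylbut-3-en-2-ol and BF3·OEt2 in dioxane at room temperature replaces the anionic alkylation by electrophilic aromatic substitution with a prenyl cation equivalent, in which O-alkylation is not productive. This fallback makes no new compound (F0).

**Further compounds**
F1 | step 5 | 3-acetyl-2,4,6-trihydroxy-5-(3-methylbut-2-en-1-yl)benzaldehyde | CC(=O)c1c(O)c(C=O)c(O)c(CC=C(C)C)c1O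
F2 | step 5 | (E)-3-{[3-acetyl-2,4,6-trihydroxy-5-(3-methylbut-2-en-1-yl)phenyl]methylidene}-6-ethyl-5-methyl-2H-pyran-2,4(3H)-dione | CCC1=C(C)C(=O)/C(=C\c2c(O)c(CC=C(C)C)c(O)c(C(C)=O)c2O)C(=O)O1
F3 | step 4 | 1-[3-(1H-benzotriazol-1-ylmethyl)-2,4,6-trihydroxy-5-(3-methylbut-2-en-1-yl)phenyl]ethanone | CC(=O)c1c(O)c(Cn2nnc3ccccc32)c(O)c(CC=C(C)C)c1O
F0 | step 3 | none | none
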